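## Retrosynthetic overview

1. Target ⇐ its hydroquinone dimethyl ether (oxidative demethylation, then quinone reduction) ⇐ Pd-catalysed enolate alkenylation joining a cyclopentyl methyl ketone to an aryl-bearing (Z)-vinyl iodide; this makes the CH2–C(Me)= bond of the skipped enone with its geometry.
2. That methyl ketone, which already carries the γ-hydroxy enone, ⇐ cis-fused enol lactone + (E)-LiCH=CH–C(Me)2OLi (acyl substitution; the released ketone is protected as its enolate).
3. Enol lactone ⇐ cis-1,2-dimethyl-2-(2-oxopropyl)cyclopentane-1-carboxylate ⇐ key photochemical 1,3-acyl transposition of a 3-acetyl-1,2,2-trimethylcyclopentane-1-carboxylate: Norrish–Yang C–C bond formation between the acetyl carbon and the cis C2 methyl, then alkoxy-radical ring opening that leaves C3 as CH2.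
4. That keto ester ⇐ (1S,3R)-camphoric acid, which supplies the cyclopentane, one quaternary stereocentre and the stereocentre that directs the second. Vinyl iodide ⇐ 4-methoxy-2-methylphenol + (Z)-1-bromo-3-iodobut-2-ene (from but-2-yn-1-ol).
5. Rings: cyclopentane and arene are bought; the only rings made are temporary, first the cyclobutanol (step 3), then the enol lactone (step 4), and both are opened again.

Assumption: (1S,3R)-(−)-camphoric acid is taken as a catalogue compound (also available by nitric acid oxidation of (−)-camphor or (−)-borneol). Locants C1–C3 quoted in steps 1–3 are those of camphoric acid.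

## Route

Step 1
Reactants: 1 (1S,3R)-1,2,2-trimethylcyclopentane-1,3-dicarboxylic acid [(−)-camphoric acid; the two CO2H groups are cis]
Product: 2 (1S,3R)-3-acetyl-1,2,2-trimethylcyclopentane-1-carboxylic acid
Conditions: MeLi (4 equiv), THF, 0 °C → rt; inverse quench into 2 M HCl, 0 °C
Reagents that add atoms: methyllithium, C[Li]
Why: Methyl ketone synthesis from a lithium carboxylate and MeLi: only the carboxylate on the secondary carbon C3 adds MeLi (the C1 carboxylate sits on a tertiary carbon next to a quaternary one), the gem-diolate cannot enolise so C3 keeps its bought configuration, and C1 is untouched.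

Step 2
Reactants: 2 (1S,3R)-3-acetyl-1,2,2-trimethylcyclopentane-1-carboxylic acid
Product: 3 tert-butyl (1S,3R)-3-acetyl-1,2,2-trimethylcyclopentane-1-carboxylate
Conditions: Cl3CC(=NH)OtBu (2.5 equiv), BF3·OEt2 (5 mol %), CH2Cl2/cyclohexane, rt
Reagents that add atoms: tert-butyl 2,2,2-trichloroacetimidate, CC(C)(C)OC(=N)C(Cl)(Cl)Cl
Why: Acid-catalysed O-tert-butylation by the imidate forms the ester at oxygen, so hindrance at the acyl carbon does not matter; the ester masks the acid, which the photo-oxidant of step 3 would otherwise decarboxylate.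

Step 3
Reactants: 3 tert-butyl (1S,3R)-3-acetyl-1,2,2-trimethylcyclopentane-1-carboxylate
Product: 5 tert-butyl (1S,2S)-1,2-dimethyl-2-(2-oxopropyl)cyclopentane-1-carboxylate, via Yang cyclobutanol 4 (not isolated)
Conditions: hν (300 nm), degassed MeCN (0.02 M), rt; then [Ir(dF(CF3)ppy)2(5,5′-d(CF3)bpy)]PF6 (2 mol %), 2,4,6-triisopropylbenzenethiol (20 mol %), Bu4P[(MeO)2PO2] (30 mol %), hν (450 nm), rt; recovered 3 is recycled
Reagents that add atoms: none
Why: Proposed new method: a one-flask photochemical 1,3-acyl transposition – n→π* excitation of the acetyl group, 1,5-hydrogen transfer from the C2 methyl cis to it and collapse of the 1,4-biradical give the cis-fused cyclobutanol 4 (only the cis methyl can close to a cis-fused bicyclo[3.2.0]heptane, so the bought C3 centre fixes the new quaternary centre and is then erased); proton-coupled electron transfer from the O–H bond then gives the alkoxy radical, β-scission of the ring-fusion bond releases strain and gives the secondary cyclopentyl radical (cleavage toward the primary radical only regenerates 3), and hydrogen transfer from the thiol completes the net shift; the closest known reaction types are the Norrish–Yang cyclisation of 20-oxo steroids onto the C18 methyl and the light-driven ring-opening isomerisation of cyclic alcohols by proton-coupled electron transfer.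

Step 4
Reactants: 5 tert-butyl (1S,2S)-1,2-dimethyl-2-(2-oxopropyl)cyclopentane-1-carboxylate
Product: 7 (4aS,7aS)-3,4a,7a-trimethyl-4a,5,6,7-tetrahydrocyclopenta[c]pyran-1(7aH)-one, via keto acid 6 (not isolated)
Conditions: TFA, CH2Cl2, 0 °C → rt; evaporate; Ac2O, NaOAc, 120 °C
Reagents that add atoms: none
Why: Acidolysis of the tert-butyl ester (loss of isobutene) followed by enol lactonisation of the δ-keto acid through its mixed anhydride; the six-membered ring closes only because CO2H and CH2COCH3 are cis, and neither quaternary centre is touched.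

Step 5
Reactants: 8 2-methylbut-3-yn-2-ol
Product: 9 (3E)-2-methyl-4-(tributylstannyl)but-3-en-2-ol
Conditions: Bu3SnH (1.1 equiv), AIBN (5 mol %), toluene, 80 °C
Reagents that add atoms: tributyltin hydride, CCCC[SnH](CCCC)CCCC
Why: Radical hydrostannation of a terminal alkyne; reversible stannyl-radical addition equilibrates the product to the (E)-β-stannyl alkene.

Step 6
Reactants: 7 (4aS,7aS)-3,4a,7a-trimethyl-4a,5,6,7-tetrahydrocyclopenta[c]pyran-1(7aH)-one, 9 (3E)-2-methyl-4-(tributylstannyl)but-3-en-2-ol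
Product: 11 (2E)-1-[(1S,2S)-1,2-dimethyl-2-(2-oxopropyl)cyclopentyl]-4-hydroxy-4-methylpent-2-en-1-one, via dilithio vinyl reagent 10 (not isolated)
Conditions: 9 (1.5 equiv), n-BuLi (3.0 equiv), THF, −78 → −30 °C; then 7, −78 → 0 °C; aq. NH4Cl
Reagents that add atoms: none
Why: Tin–lithium exchange (E geometry retained) and addition of the vinyllithium to the enol lactone (Fujimoto–Belleau-type opening): the adduct collapses to the enone while the methyl ketone is released as its enolate and so is protected, and the neopentyl-type enone carbonyl resists a second addition.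

Step 7
Reactants: 12 but-2-yn-1-ol
Product: 13 (2Z)-3-iodobut-2-en-1-ol
Conditions: NaAlH2(OCH2CH2OCH3)2 (1.5 equiv), Et2O, 0 °C → rt; then I2, THF, −78 °C
Reagents that add atoms: iodine, II
Why: Alkoxide-directed trans-hydroalumination of the propargylic alcohol places aluminium on C3 cis to the CH2O group, and iodinolysis with retention gives the (Z)-vinyl iodide.

Step 8
Reactants: 13 (2Z)-3-iodobut-2-en-1-ol
Product: 14 (2Z)-1-bromo-3-iodobut-2-ene
Conditions: PBr3 (0.4 equiv), Et2O, 0 °C
Reagents that add atoms: phosphorus tribromide, BrP(Br)Br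
Why: SN2 bromination of a primary allylic alcohol through its phosphite ester; the alkene geometry is not involved.

Step 9
Reactants: 15 4-methoxy-2-methylphenol, 14 (2Z)-1-bromo-3-iodobut-2-ene
Product: 17 1-[(2Z)-3-iodobut-2-en-1-yl]-2,5-dimethoxy-3-methylbenzene, via allylphenol 16 (not isolated)
Conditions: NaH (1.05 equiv), toluene, 0 °C; 14, rt; then DMF, NaH (1.3 equiv), MeI, 0 °C → rt
Reagents that add atoms: iodomethane, CI
Why: ortho-C-alkylation of a sodium phenoxide in a non-polar solvent (tight ion pair, SN2 at the primary allylic bromide without allylic shift), then Williamson methylation; C6 is the only free ortho position (C2 carries methyl, C4 methoxy) and the vinyl iodide is inert.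

Step 10
Reactants: 11 (2E)-1-[(1S,2S)-1,2-dimethyl-2-(2-oxopropyl)cyclopentyl]-4-hydroxy-4-methylpent-2-en-1-one, 17 1-[(2Z)-3-iodobut-2-en-1-yl]-2,5-dimethoxy-3-methylbenzene
Product: 18 (2E)-1-[(1S,2S)-2-[(4Z)-6-(2,5-dimethoxy-3-methylphenyl)-4-methyl-2-oxohex-4-en-1-yl]-1,2-dimethylcyclopentyl]-4-hydroxy-4-methylpent-2-en-1-one
Conditions: LiN(SiMe3)2 (3.2 equiv), THF, −78 °C; then Pd(dba)2 (5 mol %), 1,2,3,4,5-pentaphenyl-1′-(di-tert-butylphosphino)ferrocene (10 mol %), 17 (1.1 equiv), toluene, −78 °C → rt; AcOH, −78 °C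
Reagents that add atoms: none
Why: Pd-catalysed α-alkenylation of a ketone enolate: the kinetic lithium enolate forms at the methyl group (the other α-carbon is a neopentyl CH2), oxidative addition and reductive elimination at zerovalent palladium retain the (Z) geometry of 17, and excess base holds the product as its dienolate, which is protonated at the α-carbon at −78 °C to give the β,γ-enone; the quaternary centres are not involved.

Step 11
Reactants: 18 (2E)-1-[(1S,2S)-2-[(4Z)-6-(2,5-dimethoxy-3-methylphenyl)-4-methyl-2-oxohex-4-en-1-yl]-1,2-dimethylcyclopentyl]-4-hydroxy-4-methylpent-2-en-1-one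
Product: 20 (2E)-1-[(1S,2S)-2-[(4Z)-6-(2,5-dihydroxy-3-methylphenyl)-4-methyl-2-oxohex-4-en-1-yl]-1,2-dimethylcyclopentyl]-4-hydroxy-4-methylpent-2-en-1-one (CNP0212540.3), via quinone 19 (not isolated)
Conditions: (NH4)2Ce(NO3)6 (2.5 equiv), MeCN/H2O 2:1, 0 °C; then aq. Na2S2O4, Et2O, rt, argon
Reagents that add atoms: water, O
Why: Oxidative demethylation of the p-dimethoxyarene by (NH4)2Ce(NO3)6 (both quinone oxygens come from water) and in-flask dithionite reduction of the quinone; the alkenes, ketones, tertiary alcohol and both stereocentres are untouched at 0 °C.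

## Compound list

1 | (1S,3R)-1,2,2-trimethylcyclopentane-1,3-dicarboxylic acid [(−)-camphoric acid] | C[C@]1(C(=O)O)CC[C@@H](C(=O)O)C1(C)C | starting material
2 | (1S,3R)-3-acetyl-1,2,2-trimethylcyclopentane-1-carboxylic acid | C[C@]1(C(=O)O)CC[C@@H](C(C)=O)C1(C)C | intermediate
3 | tert-butyl (1S,3R)-3-acetyl-1,2,2-trimethylcyclopentane-1-carboxylate | C[C@]1(C(=O)OC(C)(C)C)CC[C@@H](C(C)=O)C1(C)C | intermediate
4 | tert-butyl (1R,2S,5R)-6-hydroxy-1,2,6-trimethylbicyclo[3.2.0]heptane-2-carboxylate (Yang cyclobutanol, both C6 epimers, not isolated) | C[C@]1(C(=O)OC(C)(C)C)CC[C@H]2C(C)(O)C[C@@]12C | intermediate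
5 | tert-butyl (1S,2S)-1,2-dimethyl-2-(2-oxopropyl)cyclopentane-1-carboxylate | CC(=O)C[C@]1(C)CCC[C@]1(C)C(=O)OC(C)(C)C | intermediate
6 | (1S,2S)-1,2-dimethyl-2-(2-oxopropyl)cyclopentane-1-carboxylic acid (not isolated) | CC(=O)C[C@]1(C)CCC[C@]1(C)C(=O)O | intermediate
7 | (4aS,7aS)-3,4a,7a-trimethyl-4a,5,6,7-tetrahydrocyclopenta[c]pyran-1(7aH)-one (cis-fused enol lactone) | CC1=C[C@]2(C)CCC[C@]2(C)C(=O)O1 | intermediate
8 | 2-methylbut-3-yn-2-ol | CC(C)(O)C#C | starting material
9 | (3E)-2-methyl-4-(tributylstannyl)but-3-en-2-ol | CCCC[Sn](CCCC)(CCCC)/C=C/C(C)(C)O | intermediate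
10 | lithium (3E)-4-lithio-2-methylbut-3-en-2-olate (not isolated) | [Li]/C=C/C(C)(C)O[Li] | intermediate
11 | (2E)-1-[(1S,2S)-1,2-dimethyl-2-(2-oxopropyl)cyclopentyl]-4-hydroxy-4-methylpent-2-en-1-one | CC(=O)C[C@]1(C)CCC[C@]1(C)C(=O)/C=C/C(C)(C)O | intermediate
12 | but-2-yn-1-ol | CC#CCO | starting material
13 | (2Z)-3-iodobut-2-en-1-ol | C/C(I)=C/CO | intermediate
14 | (2Z)-1-bromo-3-iodobut-2-ene | C/C(I)=C/CBr | intermediate
15 | 4-methoxy-2-methylphenol | Cc1cc(OC)ccc1O | starting material
16 | 2-[(2Z)-3-iodobut-2-en-1-yl]-4-methoxy-6-methylphenol (not isolated) | C/C(I)=C/Cc1cc(OC)cc(C)c1O | intermediate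
17 | 1-[(2Z)-3-iodobut-2-en-1-yl]-2,5-dimethoxy-3-methylbenzene | C/C(I)=C/Cc1cc(OC)cc(C)c1OC | intermediate
18 | (2E)-1-[(1S,2S)-2-[(4Z)-6-(2,5-dimethoxy-3-methylphenyl)-4-methyl-2-oxohex-4-en-1-yl]-1,2-dimethylcyclopentyl]-4-hydroxy-4-methylpent-2-en-1-one | C/C(=C/Cc1cc(OC)cc(C)c1OC)CC(=O)C[C@]1(C)CCC[C@]1(C)C(=O)/C=C/C(C)(C)O | intermediate
19 | 2-[(2Z)-6-{(1S,2S)-2-[(2E)-4-hydroxy-4-methylpent-2-enoyl]-1,2-dimethylcyclopentyl}-3-methyl-5-oxohex-2-en-1-yl]-6-methylcyclohexa-2,5-diene-1,4-dione (not isolated) | C/C(=C/CC1=CC(=O)C=C(C)C1=O)CC(=O)C[C@]2(C)CCC[C@]2(C)C(=O)/C=C/C(C)(C)O | intermediate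
20 | (2E)-1-[(1S,2S)-2-[(4Z)-6-(2,5-dihydroxy-3-methylphenyl)-4-methyl-2-oxohex-4-en-1-yl]-1,2-dimethylcyclopentyl]-4-hydroxy-4-methylpent-2-en-1-one | C/C(=C/Cc1cc(O)cc(C)c1O)CC(=O)C[C@]1(C)CCC[C@]1(C)C(=O)/C=C/C(C)(C)O | target

## Step count and risks

Total step count: 11. Longest linear sequence: 7 steps (steps 1, 2, 3, 4, 6, 10, 11).

The three steps most likely to fail:

Step 3 (the proposed transposition). The Yang cyclisation competes with cleavage of the 1,4-biradical and with photo-epimerisation at C3, and the alkoxy-radical relay has not been run on such a substrate. The fallback uses only precedented, stoichiometric chemistry; it sets out from 3 and comes back to the route at 5. Irradiate 3 at 300 nm in tert-butanol and isolate cyclobutanol 4, as is done for 20-oxopregnanes. Fragment 4 through its hypoiodite (PhI(OAc)2, I2, cyclohexane, visible light); this oxidative β-fragmentation cleaves the ring-fusion bond and traps the radical as the secondary iodide tert-butyl (1S,2S,3RS)-3-iodo-1,2-dimethyl-2-(2-oxopropyl)cyclopentane-1-carboxylate F1. Remove the iodine with Bu3SnH/AIBN (toluene, 80 °C) to give 5.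

Step 10 (enolate alkenylation). The lithium enolate of 11 may add to the enone carbonyl, and the product may be alkenylated twice or slip into conjugation. The fallback sets out from 11 and 17 and comes back at 18, and it takes the coupling off the strongly basic lithium enolate. Trap the kinetic enolate at −78 °C (LiN(SiMe3)2 with Me3SiCl present from the start) as (2E)-1-[(1S,2S)-1,2-dimethyl-2-{2-[(trimethylsilyl)oxy]prop-2-en-1-yl}cyclopentyl]-4-methyl-4-[(trimethylsilyl)oxy]pent-2-en-1-one F2. Couple F2 with 17 as its tributyltin enolate under neutral conditions (Bu3SnF, PdCl2[P(o-tol)3]2, toluene, 80 °C; Migita–Kuwajima alkenylation) to give (2E)-1-[(1S,2S)-2-[(4Z)-6-(2,5-dimethoxy-3-methylphenyl)-4-methyl-2-oxohex-4-en-1-yl]-1,2-dimethylcyclopentyl]-4-methyl-4-[(trimethylsilyl)oxy]pent-2-en-1-one F3. Cleave the tertiary silyl ether with AcOH in THF/H2O to reach 18.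

Step 9 (phenoxide C-allylation). O-allylation can dominate and the yield of the ortho-C product is typically moderate. The fallback sets out from 15 (with 14) and comes back at 17, and it makes the aryl–allyl bond by cross-coupling instead. Brominate 15 ortho to the hydroxyl (NBS, CH2Cl2, 0 °C) to 2-bromo-4-methoxy-6-methylphenol F4. Methylate (MeI, K2CO3, acetone) to 1-bromo-2,5-dimethoxy-3-methylbenzene F5. Form (2,5-dimethoxy-3-methylphenyl)magnesium bromide F6 (Mg, THF) and couple it with bromide 14 under Li2CuCl4 catalysis (THF, −20 °C), which gives 17 directly.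

## Further compounds

F1 | step 3 | tert-butyl (1S,2S,3RS)-3-iodo-1,2-dimethyl-2-(2-oxopropyl)cyclopentane-1-carboxylate | CC(=O)C[C@]1(C)C(I)CC[C@]1(C)C(=O)OC(C)(C)C
F2 | step 10 | (2E)-1-[(1S,2S)-1,2-dimethyl-2-{2-[(trimethylsilyl)oxy]prop-2-en-1-yl}cyclopentyl]-4-methyl-4-[(trimethylsilyl)oxy]pent-2-en-1-one | C=C(O[Si](C)(C)C)C[C@]1(C)CCC[C@]1(C)C(=O)/C=C/C(C)(C)O[Si](C)(C)C
F3 | step 10 | (2E)-1-[(1S,2S)-2-[(4Z)-6-(2,5-dimethoxy-3-methylphenyl)-4-methyl-2-oxohex-4-en-1-yl]-1,2-dimethylcyclopentyl]-4-methyl-4-[(trimethylsilyl)oxy]pent-2-en-1-one | C/C(=C/Cc1cc(OC)cc(C)c1OC)CC(=O)C[C@]1(C)CCC[C@]1(C)C(=O)/C=C/C(C)(C)O[Si](C)(C)C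
F4 | step 9 | 2-bromo-4-methoxy-6-methylphenol | Cc1cc(OC)cc(Br)c1O
F5 | step 9 | 1-bromo-2,5-dimethoxy-3-methylbenzene | COc1cc(C)c(OC)c(Br)c1
F6 | step 9 | (2,5-dimethoxy-3-methylphenyl)magnesium bromide | COc1cc(C)c(OC)c([Mg]Br)c1
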